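(The data are simulated with made-up constants, noise included.)

**The ratio.** Saturday's and Monday's flasks charge 500 starting material per free catalyst, so each catalyst has to go round again and again. Catalyst intermediate C holds one starting material per catalyst, so it can carry 0.200% of the charge, and the contest lies between starting material and product.

in all of them: starting material 0.18 M; partner 0.171 M

| flask | protic impurity | free catalyst | remark | time |
|---|---|---|---|---|
| alder | 3.6 mM | 0.18 mM | run made earlier |  |
| birch | 3.6 mM | 0.27 mM | run made earlier |  |
| Saturday's | 3.60 mM | 0.36 mM |  | 2.0 h |
| Monday's | 3.60 mM | 0.36 mM |  | 2.5 h |

- alder (time / min: starting material / %, catalyst intermediate C / %, product / %): 30.0: 91, 0, 3; 60.0: 92, 0, 9; 90.0: 87, 0, 12; 120: 83, 2, 17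
- birch (time / min: starting material / %, catalyst intermediate C / %, product / %): 15.0: 94, 0, 2; 40.0: 92, 0, 8; 80.0: 80, 0, 17; 120: 76, 0, 21

(readings scatter by 1.5 percentage points)

- steps thought possible: catalyst intermediate A <-> catalyst intermediate B; partner + free catalyst -> catalyst intermediate A; starting material + catalyst intermediate B -> catalyst intermediate C; free catalyst -> spent catalyst; starting material + protic impurity -> quenched substrate; catalyst intermediate C -> free catalyst + product

1. which of these there is most of at the end, counted by the starting material in it, Saturday's (catalyst intermediate C / product / starting material)
2. which of these there is most of at the end, counted by the starting material in it, Monday's (catalyst intermediate C / product / starting material)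
3. final amount of the leader among these, as a percentage of the starting material charged, in Saturday's
4. final amount of the leader among these, as a percentage of the starting material charged, in Monday's

**First instants.** The protic impurity can quench 2.00% of the starting material, counting its whole charge, while the catalyst begins its round.

**The middle.** I divide the last product reading by the catalyst charged and the time. Alder gives 85.0 /h and birch 70.0 /h, each from a reading that scatters by 1.5 percentage points. I carry their mean, 77.5 /h, as the turnover rate, the product made per catalyst charged per hour over a run, usually called the turnover frequency.

**The end.** Partner is the limiting reagent: its charge is 95.0% of the starting material and less than what the impurity leaves. By that count the final state holds 3.00% of the starting material unused. At my turnover rate, though, the partner lasts 6.13 h, longer than Monday's 2.5 h, so both flasks stop well short of that state. Holding the rate steady, I reckon product at 31.0% on Saturday's and 38.8% on Monday's, which leaves starting material at 67.0% and 59.2%.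

**The forecast.** It names starting material as leader in both flasks, with 68% (63% to 73%) on Saturday's and 62% (56% to 68%) on Monday's. Its Monday's figure is higher than my 59.2%, “Allowing for mild decay”.

**The result.** Starting material leads, at 67.6% on Saturday's and 61.4% on Monday's.

    catalyst intermediate A ⇌ catalyst intermediate B (K = 3.10, k = 300 /h)
    partner + free catalyst → catalyst intermediate A (k = 810 /M/h)
    starting material + catalyst intermediate B → catalyst intermediate C (k = 8400 /M/h)
    free catalyst → spent catalyst (k = 8.10 × 10⁻⁴ /h)
    starting material + protic impurity → quenched substrate (k = 460 /M/h)
    catalyst intermediate C → free catalyst + product (k = 21000 /h)

**What ran.** In Monday's flask the protic impurity stood at 0% by 1.25 h, with 2.00% of the starting material quenched. The round ran on to 2.50 h with 70.9% of the catalyst free, 22.2% as catalyst intermediate A, 6.50% as catalyst intermediate B, 0.287% as catalyst intermediate C and 0.136% spent, a step that makes no difference to the starting material left. The turnover rate came to 75.9 /h on Saturday's and 73.3 /h on Monday's, and a neighbour of Monday's charged with 0.11 M of starting material turned 56.1% of that charge into product, a turnover rate of 68.6 /h.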